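The isoflavone is disconnected at C4–C4a, C2–C3 and O1–C2: ring A is 5-methoxyresorcinol, C4, C3 and ring B are an arylacetic acid, and C2 is the formyl carbon of DMF. The key step uses the phloroglucinol-type oxygen pattern of ring A (O1, 5-OMe, 7-OH), which makes C4a strongly nucleophilic and leaves exactly one free hydroxyl next to the new C4 ketone, together with the acidity of the C3 methylene, to assemble ring C in one pot. Its acid partner is unprotected (3-bromo-4,5-dihydroxyphenyl)acetic acid; the bromine at C5' is the handle from which ring D is later annulated across C5' and O4' by Heck coupling and cyclodehydration.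

Key step: step 3

Remark: the target has no stereocentre; the only stereo-element on the route is the E alkene made in step 5, which ends as the ring D double bond.

Step 1
Reactants: 1 homovanillic acid, (4-hydroxy-3-methoxyphenyl)acetic acid
Product: 2 (3-bromo-4-hydroxy-5-methoxyphenyl)acetic acid
Conditions: Br2 (1.05 equiv), AcOH, rt
Reagents that add atoms: bromine, BrBr
Why: Electrophilic aromatic bromination of a para-substituted guaiacol, in which the free hydroxyl is the strongest donor and its para position is blocked by the CH2CO2H chain, so bromine should enter ortho to OH (C5), as it does with vanillin.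

Step 2
Reactants: 2 (3-bromo-4-hydroxy-5-methoxyphenyl)acetic acid
Product: 3 (3-bromo-4,5-dihydroxyphenyl)acetic acid
Conditions: BBr3 (3.5 equiv), CH2Cl2, −78 °C → rt; then H2O
Reagents that add atoms: none
Why: BBr3 cleavage of the aryl methyl ether unmasks the catechol while the molecule holds no other methyl ether, so the 5-OMe of ring A is never exposed to demethylating conditions; the aryl bromide and the acid chain are inert.

Step 3
Reactants: 3 (3-bromo-4,5-dihydroxyphenyl)acetic acid; 4 5-methoxyresorcinol; 5 N,N-dimethylformamide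
Product: 8 3-(3-bromo-4,5-dihydroxyphenyl)-7-hydroxy-5-methoxy-4H-chromen-4-one, via deoxybenzoin 6 (not isolated), via enaminone 7 (not isolated)
Conditions: BF3·OEt2 (neat), 80 °C; then DMF, MeSO2Cl, 50 → 80 °C; aq NaOAc
Reagents that add atoms: N,N-dimethylformamide (5, source of C2), CN(C)C=O
Why: BF3·OEt2 turns the carboxylic acid of 3 into an acylating species that attacks the electron-rich ring of 4 in a Friedel–Crafts C-acylation (C4–C4a), and it holds deoxybenzoin 6 as a boron chelate between the ketone and its single ortho hydroxyl. DMF and MeSO2Cl then form a Vilsmeier-type iminium salt that aminomethylenates the doubly activated C3 methylene to enaminone 7 (C2–C3), after which the ortho hydroxyl adds to the enamine carbon and dimethylamine is expelled (O1–C2). The closest known reaction type is the one-pot BF3·OEt2/DMF/MeSO2Cl synthesis of polyhydroxyisoflavones from unprotected phenols and arylacetic acids. Ring C closes by a 6-endo-trig oxa-conjugate addition followed by elimination, and no stereocentre is created. The selectivity needed is acylation of 4 at C4 or C6 (between OH and OMe, para to the other OH) and not at C2; the two equivalent sites, each para to a free hydroxyl, should favour this, and the minor 5-hydroxy-7-methoxy isomer from C2 attack carries a chelated 5-OH and should be far less polar and removable. The bromocatechol ring of 3 is much less nucleophilic than ring A and is further damped by boron complexation, so self-acylation should not compete, and any O-formyl or boron esters are hydrolysed in the aqueous work-up.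

Step 4
Reactants: 8 3-(3-bromo-4,5-dihydroxyphenyl)-7-hydroxy-5-methoxy-4H-chromen-4-one
Product: 9 7-acetoxy-3-(3,4-diacetoxy-5-bromophenyl)-5-methoxy-4H-chromen-4-one
Conditions: Ac2O, pyridine, DMAP (cat.), rt
Reagents that add atoms: acetic anhydride, CC(=O)OC(C)=O
Why: Standard O-acetylation of all three phenols masks the catechol and the 7-OH, which would otherwise bind palladium and be oxidised under the hot basic conditions of the next step.

Step 5
Reactants: 9 7-acetoxy-3-(3,4-diacetoxy-5-bromophenyl)-5-methoxy-4H-chromen-4-one; 10 2-methylbut-3-en-2-ol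
Product: 11 7-acetoxy-3-{3,4-diacetoxy-5-[(E)-3-hydroxy-3-methylbut-1-en-1-yl]phenyl}-5-methoxy-4H-chromen-4-one
Conditions: Pd(OAc)2 (5 mol %), P(o-tol)3 (15 mol %), Et3N, MeCN, 95 °C, sealed tube
Reagents that add atoms: none
Why: Mizoroki–Heck reaction in which the C5'–Br bond adds to zerovalent palladium, the terminal alkene inserts with aryl delivery to its CH2 end, and syn β-hydride elimination can only take a benzylic hydrogen because the carbinol carbon bears none, so the E-styrenyl tertiary alcohol should result; aryl acetates tolerate Et3N in the absence of nucleophiles.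

Step 6
Reactants: 11 7-acetoxy-3-{3,4-diacetoxy-5-[(E)-3-hydroxy-3-methylbut-1-en-1-yl]phenyl}-5-methoxy-4H-chromen-4-one
Product: 12 3-{3,4-dihydroxy-5-[(E)-3-hydroxy-3-methylbut-1-en-1-yl]phenyl}-7-hydroxy-5-methoxy-4H-chromen-4-one
Conditions: K2CO3 (cat.), MeOH, 0 °C → rt, Ar; AcOH quench
Reagents that add atoms: none
Why: Base-catalysed transesterification of the three aryl acetates, by far the most labile groups present, should free the phenols without touching the tertiary allylic alcohol, the E alkene or the chromone under brief, cold, oxygen-free conditions.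

Step 7
Reactants: 12 3-{3,4-dihydroxy-5-[(E)-3-hydroxy-3-methylbut-1-en-1-yl]phenyl}-7-hydroxy-5-methoxy-4H-chromen-4-one
Product: 13 glycyrrhizaisoflavone B, 7-hydroxy-3-(8-hydroxy-2,2-dimethyl-2H-chromen-6-yl)-5-methoxy-4H-chromen-4-one
Conditions: PPTS (cat.), 1,4-dioxane/toluene, 80 °C
Reagents that add atoms: none
Why: Acid-catalysed cyclodehydration in which ionisation of the tertiary allylic alcohol gives an allyl cation/ortho-quinone methide that can rotate about the former double bond, and O4', the only hydroxyl ortho to the side chain, closes onto the CMe2 terminus (oxa-6π-electrocyclisation) to the 2,2-dimethyl-2H-chromene; the mild acid should spare the 5-OMe and the chromone.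

Compound list
1 | homovanillic acid, (4-hydroxy-3-methoxyphenyl)acetic acid | COc1cc(CC(=O)O)ccc1O | starting material
2 | (3-bromo-4-hydroxy-5-methoxyphenyl)acetic acid | COc1cc(CC(=O)O)cc(Br)c1O | intermediate
3 | (3-bromo-4,5-dihydroxyphenyl)acetic acid | OC(=O)Cc1cc(O)c(O)c(Br)c1 | intermediate
4 | 5-methoxyresorcinol, 5-methoxybenzene-1,3-diol | COc1cc(O)cc(O)c1 | starting material
5 | N,N-dimethylformamide | CN(C)C=O | starting material
6 | deoxybenzoin, 2-(3-bromo-4,5-dihydroxyphenyl)-1-(2,4-dihydroxy-6-methoxyphenyl)ethan-1-one (not isolated) | COc1cc(O)cc(O)c1C(=O)Cc1cc(O)c(O)c(Br)c1 | intermediate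
7 | enaminone, (E)-2-(3-bromo-4,5-dihydroxyphenyl)-1-(2,4-dihydroxy-6-methoxyphenyl)-3-(dimethylamino)prop-2-en-1-one (not isolated; drawn E, geometry labile and immaterial) | COc1cc(O)cc(O)c1C(=O)/C(=C/N(C)C)c1cc(O)c(O)c(Br)c1 | intermediate
8 | 3-(3-bromo-4,5-dihydroxyphenyl)-7-hydroxy-5-methoxy-4H-chromen-4-one | COc1cc(O)cc2occ(-c3cc(O)c(O)c(Br)c3)c(=O)c12 | intermediate
9 | 7-acetoxy-3-(3,4-diacetoxy-5-bromophenyl)-5-methoxy-4H-chromen-4-one | COc1cc(OC(C)=O)cc2occ(-c3cc(OC(C)=O)c(OC(C)=O)c(Br)c3)c(=O)c12 | intermediate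
10 | 2-methylbut-3-en-2-ol | C=CC(C)(C)O | starting material
11 | 7-acetoxy-3-{3,4-diacetoxy-5-[(E)-3-hydroxy-3-methylbut-1-en-1-yl]phenyl}-5-methoxy-4H-chromen-4-one | COc1cc(OC(C)=O)cc2occ(-c3cc(OC(C)=O)c(OC(C)=O)c(/C=C/C(C)(C)O)c3)c(=O)c12 | intermediate
12 | 3-{3,4-dihydroxy-5-[(E)-3-hydroxy-3-methylbut-1-en-1-yl]phenyl}-7-hydroxy-5-methoxy-4H-chromen-4-one | COc1cc(O)cc2occ(-c3cc(O)c(O)c(/C=C/C(C)(C)O)c3)c(=O)c12 | intermediate
13 | glycyrrhizaisoflavone B, 7-hydroxy-3-(8-hydroxy-2,2-dimethyl-2H-chromen-6-yl)-5-methoxy-4H-chromen-4-one | COc1cc(O)cc2occ(-c3cc(O)c4c(c3)C=CC(C)(C)O4)c(=O)c12 | target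

Total step count: 7. Longest linear sequence: 7 steps (1 → 2 → 3 → 8 → 9 → 11 → 12 → 13).

Steps most likely to fail

Step 3. The acylation may take place at the carbon of 4 that lies between its two hydroxyls, or in both modes in a mixture that resists separation, so that ring A ends with the 5-hydroxy-7-methoxy pattern. The fallback sets out from 3 and replaces 4 by symmetrical phloroglucinol, for which only one acylation mode exists. BF3·OEt2 acylation should give 2-(3-bromo-4,5-dihydroxyphenyl)-1-(2,4,6-trihydroxyphenyl)ethan-1-one F1, and ring closure with DMF and MeSO2Cl in BF3·OEt2 should give 3-(3-bromo-4,5-dihydroxyphenyl)-5,7-dihydroxy-4H-chromen-4-one F2. Because the chelated 5-OH is the least reactive phenol, MOMCl and i-Pr2NEt in CH2Cl2 should protect O7, O3' and O4' only, giving 3-[3-bromo-4,5-bis(methoxymethoxy)phenyl]-5-hydroxy-7-(methoxymethoxy)-4H-chromen-4-one F3. Forcing methylation (Me2SO4, K2CO3, acetone, reflux) should then give 3-[3-bromo-4,5-bis(methoxymethoxy)phenyl]-5-methoxy-7-(methoxymethoxy)-4H-chromen-4-one F4, and HCl in MeOH removes the three MOM groups to come back to the route at 8.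

Step 5. The temperature that alkene insertion needs at this crowded, electron-rich aryl bromide may bring palladium black, hydrodebromination and loss of acetate, after which the freed catechol deactivates the catalyst. The fallback sets out from 9 and uses a Sonogashira coupling with 2-methylbut-3-yn-2-ol (PdCl2(PPh3)2, CuI, Et3N, THF, 60 °C), which runs cooler with a slim linear alkyne, to give 7-acetoxy-3-[3,4-diacetoxy-5-(3-hydroxy-3-methylbut-1-yn-1-yl)phenyl]-5-methoxy-4H-chromen-4-one F5. Lindlar semi-hydrogenation (H2, Pd/CaCO3 poisoned with Pb(OAc)2, quinoline, EtOAc) should give 7-acetoxy-3-{3,4-diacetoxy-5-[(Z)-3-hydroxy-3-methylbut-1-en-1-yl]phenyl}-5-methoxy-4H-chromen-4-one F6. Methanolysis as in step 6 should give 3-{3,4-dihydroxy-5-[(Z)-3-hydroxy-3-methylbut-1-en-1-yl]phenyl}-7-hydroxy-5-methoxy-4H-chromen-4-one F7, whose side chain already points towards O4' and should close under the conditions of step 7, so the route is rejoined at 13.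

Step 7. Ionisation of the tertiary allylic alcohol may be followed by proton loss to the isoprenyl diene, oligomerisation or re-protonation of the chromene, since the E alkene has to isomerise before O4' can reach the tertiary carbon. The fallback sets out from 12 and saturates the side-chain alkene (H2, Pd/C, EtOAc, rt, stopped after one equivalent) to give 3-[3,4-dihydroxy-5-(3-hydroxy-3-methylbutyl)phenyl]-7-hydroxy-5-methoxy-4H-chromen-4-one F8. Acid (p-TsOH, toluene/1,4-dioxane, 80 °C) should close the now flexible chain onto O4' to give the chroman 7-hydroxy-3-(8-hydroxy-2,2-dimethylchroman-6-yl)-5-methoxy-4H-chromen-4-one F9, and dehydrogenation with DDQ in refluxing 1,4-dioxane returns to the route at 13.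

Further compounds
F1 | step 3 | 2-(3-bromo-4,5-dihydroxyphenyl)-1-(2,4,6-trihydroxyphenyl)ethan-1-one | O=C(Cc1cc(O)c(O)c(Br)c1)c1c(O)cc(O)cc1O
F2 | step 3 | 3-(3-bromo-4,5-dihydroxyphenyl)-5,7-dihydroxy-4H-chromen-4-one | O=c1c(-c2cc(O)c(O)c(Br)c2)coc2cc(O)cc(O)c12
F3 | step 3 | 3-[3-bromo-4,5-bis(methoxymethoxy)phenyl]-5-hydroxy-7-(methoxymethoxy)-4H-chromen-4-one | COCOc1cc(O)c2c(c1)occ(-c1cc(OCOC)c(OCOC)c(Br)c1)c2=O
F4 | step 3 | 3-[3-bromo-4,5-bis(methoxymethoxy)phenyl]-5-methoxy-7-(methoxymethoxy)-4H-chromen-4-one | COCOc1cc(OC)c2c(c1)occ(-c1cc(OCOC)c(OCOC)c(Br)c1)c2=O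
F5 | step 5 | 7-acetoxy-3-[3,4-diacetoxy-5-(3-hydroxy-3-methylbut-1-yn-1-yl)phenyl]-5-methoxy-4H-chromen-4-one | COc1cc(OC(C)=O)cc2occ(-c3cc(OC(C)=O)c(OC(C)=O)c(C#CC(C)(C)O)c3)c(=O)c12
F6 | step 5 | 7-acetoxy-3-{3,4-diacetoxy-5-[(Z)-3-hydroxy-3-methylbut-1-en-1-yl]phenyl}-5-methoxy-4H-chromen-4-one | COc1cc(OC(C)=O)cc2occ(-c3cc(OC(C)=O)c(OC(C)=O)c(/C=C\C(C)(C)O)c3)c(=O)c12
F7 | step 5 | 3-{3,4-dihydroxy-5-[(Z)-3-hydroxy-3-methylbut-1-en-1-yl]phenyl}-7-hydroxy-5-methoxy-4H-chromen-4-one | COc1cc(O)cc2occ(-c3cc(O)c(O)c(/C=C\C(C)(C)O)c3)c(=O)c12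
F8 | step 7 | 3-[3,4-dihydroxy-5-(3-hydroxy-3-methylbutyl)phenyl]-7-hydroxy-5-methoxy-4H-chromen-4-one | COc1cc(O)cc2occ(-c3cc(O)c(O)c(CCC(C)(C)O)c3)c(=O)c12
F9 | step 7 | 7-hydroxy-3-(8-hydroxy-2,2-dimethylchroman-6-yl)-5-methoxy-4H-chromen-4-one | COc1cc(O)cc2occ(-c3cc(O)c4c(c3)CCC(C)(C)O4)c(=O)c12
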